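**Plan**

- Retrosynthesis: cut the C3–O ester bond (octenoate), then C1′=C2′ of the side chain, then C6–C7 together with C4a–C5 (ring B), then C8a–C8 (vinyl). This leaves a 5-hydroxy-6-methyl-δ-lactam made from D-alaninol and ethyl propiolate.
- Enabling feature: the C3 oxygen is 1,3 to C4a on the piperidine ring, C5 carries C1′, and C8a carries nitrogen. A lactam-derived 2-amidodiene C7=C8–C8a=C4a and an acrylate C6=C5–C1′(=O) hung on the C3 oxygen can therefore meet in one cycloaddition, with O3–C1′ as a temporary δ-lactone.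
- Forward order: piperidine ring first (lactam), then ring B and the temporary lactone in one operation, then C8=C8a hydrogenation, then lactol Wittig olefination to join C2′–C8′, then esterification and deprotection.
- Stereochemistry: C2 comes from D-alaninol. C3 is first made 3S (Felkin–Anh) so that the tether reaches the correct face of C4a, and is inverted to 3R when the octenoate is put on (Mitsunobu). C4a and C5 come from the tethered endo cycloaddition, C8a from hydrogenation on the convex face, and C5′ from (R)-2-propyloxirane.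

Key step: step 10

Remark: locants follow decahydroquinoline numbering (N1, C2, C3, C4, C4a, C5–C8, C8a; side chain C1′–C8′), and the target is taken as the free base.

**Route**

Step 1
Reactants: 1 (R)-2-aminopropan-1-ol (D-alaninol)
Product: 2 (R)-2-(dibenzylamino)propan-1-ol
Conditions: BnBr, K2CO3, EtOH–H2O, reflux
Reagents that add atoms: benzyl bromide, BrCc1ccccc1
Why: Double SN2 N-alkylation of the primary amine gives the N,N-dibenzylamino alcohol without touching the stereocenter.

Step 2
Reactants: 2 (R)-2-(dibenzylamino)propan-1-ol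
Product: 3 (R)-2-(dibenzylamino)propanal
Conditions: (COCl)2, DMSO, CH2Cl2, −78 °C; then Et3N; used crude at once
Reagents that add atoms: none
Why: Swern oxidation gives the N,N-dibenzylamino aldehyde, whose α-stereocenter should survive when the crude aldehyde is used immediately.

Step 3
Reactants: 3 (R)-2-(dibenzylamino)propanal; 4 ethyl propiolate
Product: 6 ethyl (4S,5R)-5-(dibenzylamino)-4-hydroxyhex-2-ynoate, via lithium ethyl propiolate 5 (not isolated)
Conditions: LiN(SiMe3)2, THF, −78 °C; then 3, −78 °C
Reagents that add atoms: none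
Why: Acetylide addition to the aldehyde under non-chelation (Felkin–Anh) control, with the bulky NBn2 group anti to the nucleophile, should give the anti (4S) amino alcohol.

Step 4
Reactants: 6 ethyl (4S,5R)-5-(dibenzylamino)-4-hydroxyhex-2-ynoate
Product: 8 (5S,6R)-5-hydroxy-6-methylpiperidin-2-one, via amino ester 7 (not isolated)
Conditions: H2 (4 atm), Pd(OH)2/C, EtOH, rt; then 78 °C
Reagents that add atoms: none
Why: Catalytic hydrogenation saturates the alkyne and hydrogenolyses both N-benzyl groups, and the freed primary amine closes the six-membered lactam by intramolecular aminolysis of the ethyl ester on warming, with neither stereocenter touched.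

Step 5
Reactants: 8 (5S,6R)-5-hydroxy-6-methylpiperidin-2-one
Product: 9 (5S,6R)-5-{[tert-butyl(dimethyl)silyl]oxy}-6-methylpiperidin-2-one
Conditions: TBSCl, imidazole, DMF, rt
Reagents that add atoms: tert-butyldimethylsilyl chloride, CC(C)(C)[Si](C)(C)Cl
Why: Imidazole-promoted O-silylation protects the secondary alcohol for the enolate chemistry that follows.

Step 6
Reactants: 9 (5S,6R)-5-{[tert-butyl(dimethyl)silyl]oxy}-6-methylpiperidin-2-one
Product: 10 tert-butyl (2R,3S)-3-{[tert-butyl(dimethyl)silyl]oxy}-2-methyl-6-oxopiperidine-1-carboxylate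
Conditions: Boc2O, Et3N, DMAP (cat.), CH2Cl2, rt
Reagents that add atoms: di-tert-butyl dicarbonate, CC(C)(C)OC(=O)OC(=O)OC(C)(C)C
Why: DMAP-catalysed N-acylation of the lactam gives the N-Boc lactam needed for clean enolisation and, later, for A(1,3) conformational control.

Step 7
Reactants: 10 tert-butyl (2R,3S)-3-{[tert-butyl(dimethyl)silyl]oxy}-2-methyl-6-oxopiperidine-1-carboxylate
Product: 12 tert-butyl (2R,3S)-3-{[tert-butyl(dimethyl)silyl]oxy}-2-methyl-6-{[(trifluoromethyl)sulfonyl]oxy}-3,4-dihydropyridine-1(2H)-carboxylate, via potassium enolate 11 (not isolated)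
Conditions: KN(SiMe3)2, THF, −78 °C; then PhNTf2, −78 → 0 °C
Reagents that add atoms: N-phenylbis(trifluoromethanesulfonimide), O=S(=O)(N(c1ccccc1)S(=O)(=O)C(F)(F)F)C(F)(F)F
Why: Enolisation at the only α-CH2 and O-triflation of the enolate give the lactam-derived vinyl triflate (an α-triflyloxy enecarbamate), a known compound class.

Step 8
Reactants: 12 the vinyl triflate; 13 tributyl(vinyl)stannane
Product: 14 tert-butyl (2R,3S)-3-{[tert-butyl(dimethyl)silyl]oxy}-6-ethenyl-2-methyl-3,4-dihydropyridine-1(2H)-carboxylate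
Conditions: Pd(PPh3)4 (5 mol %), LiCl, THF, 65 °C
Reagents that add atoms: none
Why: Stille coupling (oxidative addition of the vinyl triflate to zerovalent palladium, transmetalation from tin, reductive elimination) installs C8=C7 and completes the 2-amidodiene.

Step 9
Reactants: 14 the silyl-protected amidodiene
Product: 15 tert-butyl (2R,3S)-6-ethenyl-3-hydroxy-2-methyl-3,4-dihydropyridine-1(2H)-carboxylate
Conditions: Bu4NF, THF, 0 °C
Reagents that add atoms: none
Why: Fluoride-mediated desilylation frees the C3 hydroxyl under non-acidic conditions that the acid-sensitive enecarbamate diene should tolerate.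

Step 10
Reactants: 15 tert-butyl (2R,3S)-6-ethenyl-3-hydroxy-2-methyl-3,4-dihydropyridine-1(2H)-carboxylate; 16 acryloyl chloride
Product: 18 N-Boc-(2R,3S,4aS,5S)-3-hydroxy-2-methyl-1,2,3,4,4a,5,6,7-octahydroquinoline-5-carboxylic acid 3,5-lactone, via acrylate ester 17 (not isolated)
Conditions: iPr2NEt, toluene, 0 °C; then filter, dilute to 0.01 M, BHT (cat.), 120 °C, sealed tube
Reagents that add atoms: none
Why: O-acylation gives the acrylate, whose 2-amidodiene (C7=C8–C8a=C4a, s-cis because the s-trans form clashes with the carbamate) and tethered dienophile (C5=C6) should undergo a concerted, normal-demand intramolecular Diels–Alder reaction that forms C6–C7 and C4a–C5 together; the closest known reaction types are the Diels–Alder reactions of lactam-derived 6-vinyl enecarbamates and ester-tethered type 1 intramolecular Diels–Alder reactions with a four-atom tether. Ring B closes by the [4+2] cycloaddition itself, and the δ-lactone closes in the same event as the tether C4–C3–O–C1′ folds into a chair across the 1,3-diaxial positions C3 and C4a (fused mode). C4a is set by the tether: the acrylate hangs from the C3 oxygen, which is held axial and trans to the axial C2 methyl by A(1,3) strain with the carbamate, so C5 can reach only the upper face of C4a. C5 is set by the endo, chair-like lactone transition state, which places C1′ over C8a and therefore H5 cis to H4a. The regiochemistry needed (C4a to the α-carbon, C7 to the β-carbon) opposes the electronic preference of a 2-amidodiene and is enforced by the tether, because the bridged alternative is geometrically impossible with four tether atoms. Cycloaddition must also outrun acrylate polymerisation, which high dilution and BHT should secure.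

Step 11
Reactants: 18 the tricyclic lactone enecarbamate
Product: 19 N-Boc-(2R,3S,4aS,5S,8aR)-3-hydroxy-2-methyldecahydroquinoline-5-carboxylic acid 3,5-lactone
Conditions: H2 (4 atm), Pd/C, EtOAc, rt
Reagents that add atoms: none
Why: Heterogeneous syn hydrogenation of the trisubstituted enecarbamate should occur from the convex lower face, because the lactone bridge covers the upper face, which sets H8a cis to H4a and H5 (8aR).

Step 12
Reactants: 19 the saturated tricyclic lactone
Product: 20 the corresponding lactol (C1′ hemiacetal, both anomers)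
Conditions: iBu2AlH (1.2 equiv), CH2Cl2, −78 °C
Reagents that add atoms: none
Why: Partial lactone reduction with one hydride equivalent at low temperature stops at the aluminium hemiacetal and gives the lactol, leaving the carbamate untouched.

Step 13
Reactants: 21 (R)-2-propyloxirane; 22 vinylmagnesium bromide
Product: 23 (R)-hept-1-en-4-ol
Conditions: CuI (10 mol %), THF, −40 → 0 °C
Reagents that add atoms: none
Why: Copper-catalysed SN2 opening of the terminal epoxide at the unsubstituted carbon leaves the C–O stereocenter untouched, so the alcohol is R.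

Step 14
Reactants: 23 (R)-hept-1-en-4-ol
Product: 24 (R)-tert-butyl(hept-1-en-4-yloxy)dimethylsilane
Conditions: TBSCl, imidazole, DMF, rt
Reagents that add atoms: tert-butyldimethylsilyl chloride, CC(C)(C)[Si](C)(C)Cl
Why: Standard imidazole-promoted silylation protects the carbinol that becomes C5′–OH.

Step 15
Reactants: 24 (R)-tert-butyl(hept-1-en-4-yloxy)dimethylsilane
Product: 26 (R)-4-{[tert-butyl(dimethyl)silyl]oxy}heptan-1-ol, via alkylborane 25 (not isolated)
Conditions: 9-BBN, THF, 0 °C → rt; then NaOH, H2O2, 0 °C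
Reagents that add atoms: hydrogen peroxide, OO
Why: Anti-Markovnikov hydroboration of the terminal alkene followed by oxidation with retention gives the primary alcohol.

Step 16
Reactants: 26 (R)-4-{[tert-butyl(dimethyl)silyl]oxy}heptan-1-ol
Product: 27 (R)-tert-butyl[(1-iodoheptan-4-yl)oxy]dimethylsilane
Conditions: I2, PPh3, imidazole, CH2Cl2, 0 °C → rt
Reagents that add atoms: iodine, II
Why: Appel-type iodination converts the primary alcohol into the iodide by SN2 displacement, remote from the stereocenter.

Step 17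
Reactants: 27 (R)-tert-butyl[(1-iodoheptan-4-yl)oxy]dimethylsilane
Product: 28 [(4R)-4-{[tert-butyl(dimethyl)silyl]oxy}heptyl]triphenylphosphonium iodide
Conditions: PPh3, MeCN, 80 °C
Reagents that add atoms: triphenylphosphine, c1ccc(cc1)P(c1ccccc1)c1ccccc1
Why: SN2 quaternisation of triphenylphosphine by the primary iodide gives the Wittig salt.

Step 18
Reactants: 20 the lactol; 28 the phosphonium iodide
Product: 30 tert-butyl (2R,3S,4aS,5R,8aR)-5-[(1Z,5R)-5-{[tert-butyl(dimethyl)silyl]oxy}oct-1-en-1-yl]-3-hydroxy-2-methyloctahydroquinoline-1(2H)-carboxylate, via phosphorus ylide 29 (not isolated)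
Conditions: 28 (3.5 equiv), KN(SiMe3)2 (3.3 equiv), THF, 0 °C; then 20, 0 °C → rt
Reagents that add atoms: none
Why: Wittig olefination of a lactol (Corey-lactol type) with the non-stabilised ylide should give the cis-alkene and release the C3 hydroxyl, and C5 should not epimerise because its substituent is equatorial on ring B in the preferred conformer.

Step 19
Reactants: 30 the (Z)-alkene
Product: 31 tert-butyl (2R,3S,4aS,5S,8aR)-5-[(5R)-5-{[tert-butyl(dimethyl)silyl]oxy}octyl]-3-hydroxy-2-methyloctahydroquinoline-1(2H)-carboxylate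
Conditions: H2 (1 atm), Pd/C, EtOAc, rt
Reagents that add atoms: none
Why: Catalytic hydrogenation saturates the disubstituted alkene and creates no stereocenter.

Step 20
Reactants: 31 the (3S)-alcohol; 32 (2E)-oct-2-enoic acid
Product: 33 tert-butyl (2R,3R,4aS,5S,8aR)-5-[(5R)-5-{[tert-butyl(dimethyl)silyl]oxy}octyl]-2-methyl-3-[(2E)-oct-2-enoyloxy]octahydroquinoline-1(2H)-carboxylate
Conditions: PPh3, DIAD, toluene, 0 °C → rt
Reagents that add atoms: none
Why: Mitsunobu esterification activates the alcohol and lets the carboxylate displace it by SN2 with inversion, which installs the octenoate and corrects C3 to R in one step.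

Step 21
Reactants: 33 the protected ester
Product: 34 (2R,3R,4aS,5S,8aR)-5-[(5R)-5-hydroxyoctyl]-2-methyldecahydroquinolin-3-yl (2E)-oct-2-enoate
Conditions: TFA–H2O (9:1), 0 °C → rt
Reagents that add atoms: none
Why: Acidolysis removes the Boc carbamate (loss of the tert-butyl cation, then decarboxylation) and the secondary silyl ether together, and the enoate and all stereocenters should be unaffected.

**Compound list**

1 | (R)-2-aminopropan-1-ol (D-alaninol) | C[C@@H](N)CO | starting material
2 | (R)-2-(dibenzylamino)propan-1-ol | C[C@@H](N(Cc1ccccc1)Cc1ccccc1)CO | intermediate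
3 | (R)-2-(dibenzylamino)propanal | C[C@@H](N(Cc1ccccc1)Cc1ccccc1)C=O | intermediate
4 | ethyl propiolate | C#CC(=O)OCC | starting material
5 | lithium ethyl propiolate (ethyl 3-lithioprop-2-ynoate) | [Li]C#CC(=O)OCC | intermediate
6 | ethyl (4S,5R)-5-(dibenzylamino)-4-hydroxyhex-2-ynoate | C[C@@H](N(Cc1ccccc1)Cc1ccccc1)[C@@H](O)C#CC(=O)OCC | intermediate
7 | ethyl (4S,5R)-5-amino-4-hydroxyhexanoate | C[C@@H](N)[C@@H](O)CCC(=O)OCC | intermediate
8 | (5S,6R)-5-hydroxy-6-methylpiperidin-2-one | C[C@H]1NC(=O)CC[C@@H]1O | intermediate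
9 | (5S,6R)-5-{[tert-butyl(dimethyl)silyl]oxy}-6-methylpiperidin-2-one | C[C@H]1NC(=O)CC[C@@H]1O[Si](C)(C)C(C)(C)C | intermediate
10 | tert-butyl (2R,3S)-3-{[tert-butyl(dimethyl)silyl]oxy}-2-methyl-6-oxopiperidine-1-carboxylate | C[C@H]1N(C(=O)OC(C)(C)C)C(=O)CC[C@@H]1O[Si](C)(C)C(C)(C)C | intermediate
11 | potassium enolate of 10 | C[C@H]1N(C(=O)OC(C)(C)C)C([O-])=CC[C@@H]1O[Si](C)(C)C(C)(C)C.[K+] | intermediate
12 | tert-butyl (2R,3S)-3-{[tert-butyl(dimethyl)silyl]oxy}-2-methyl-6-{[(trifluoromethyl)sulfonyl]oxy}-3,4-dihydropyridine-1(2H)-carboxylate | C[C@H]1N(C(=O)OC(C)(C)C)C(OS(=O)(=O)C(F)(F)F)=CC[C@@H]1O[Si](C)(C)C(C)(C)C | intermediate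
13 | tributyl(vinyl)stannane | CCCC[Sn](CCCC)(CCCC)C=C | starting material
14 | tert-butyl (2R,3S)-3-{[tert-butyl(dimethyl)silyl]oxy}-6-ethenyl-2-methyl-3,4-dihydropyridine-1(2H)-carboxylate | C[C@H]1N(C(=O)OC(C)(C)C)C(C=C)=CC[C@@H]1O[Si](C)(C)C(C)(C)C | intermediate
15 | tert-butyl (2R,3S)-6-ethenyl-3-hydroxy-2-methyl-3,4-dihydropyridine-1(2H)-carboxylate | C[C@H]1N(C(=O)OC(C)(C)C)C(C=C)=CC[C@@H]1O | intermediate
16 | acryloyl chloride | C=CC(=O)Cl | starting material
17 | tert-butyl (2R,3S)-3-(acryloyloxy)-6-ethenyl-2-methyl-3,4-dihydropyridine-1(2H)-carboxylate | C[C@H]1N(C(=O)OC(C)(C)C)C(C=C)=CC[C@@H]1OC(=O)C=C | intermediate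
18 | N-Boc-(2R,3S,4aS,5S)-3-hydroxy-2-methyl-1,2,3,4,4a,5,6,7-octahydroquinoline-5-carboxylic acid 3,5-lactone (C8=C8a enecarbamate; H4a and H5 cis) | O=C1O[C@H]2C[C@H]3[C@@H]1CCC=C3N(C(=O)OC(C)(C)C)[C@@H]2C | intermediate
19 | N-Boc-(2R,3S,4aS,5S,8aR)-3-hydroxy-2-methyldecahydroquinoline-5-carboxylic acid 3,5-lactone (H4a, H5 and H8a all cis) | O=C1O[C@H]2C[C@H]3[C@@H]1CCC[C@H]3N(C(=O)OC(C)(C)C)[C@@H]2C | intermediate
20 | lactol of 19 (C1′ hemiacetal, both anomers) | OC1O[C@H]2C[C@H]3[C@@H]1CCC[C@H]3N(C(=O)OC(C)(C)C)[C@@H]2C | intermediate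
21 | (R)-2-propyloxirane | CCC[C@@H]1CO1 | starting material
22 | vinylmagnesium bromide | C=C[Mg]Br | starting material
23 | (R)-hept-1-en-4-ol | C=CC[C@H](O)CCC | intermediate
24 | (R)-tert-butyl(hept-1-en-4-yloxy)dimethylsilane | C=CC[C@H](O[Si](C)(C)C(C)(C)C)CCC | intermediate
25 | 9-[(4R)-4-{[tert-butyl(dimethyl)silyl]oxy}heptyl]-9-borabicyclo[3.3.1]nonane | C1CC2CCCC(C1)B2CCC[C@H](O[Si](C)(C)C(C)(C)C)CCC | intermediate
26 | (R)-4-{[tert-butyl(dimethyl)silyl]oxy}heptan-1-ol | OCCC[C@H](O[Si](C)(C)C(C)(C)C)CCC | intermediate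
27 | (R)-tert-butyl[(1-iodoheptan-4-yl)oxy]dimethylsilane | ICCC[C@H](O[Si](C)(C)C(C)(C)C)CCC | intermediate
28 | [(4R)-4-{[tert-butyl(dimethyl)silyl]oxy}heptyl]triphenylphosphonium iodide | [I-].c1ccccc1[P+](c1ccccc1)(c1ccccc1)CCC[C@H](O[Si](C)(C)C(C)(C)C)CCC | intermediate
29 | [(4R)-4-{[tert-butyl(dimethyl)silyl]oxy}heptylidene]triphenylphosphorane | c1ccccc1P(c1ccccc1)(c1ccccc1)=CCC[C@H](O[Si](C)(C)C(C)(C)C)CCC | intermediate
30 | tert-butyl (2R,3S,4aS,5R,8aR)-5-[(1Z,5R)-5-{[tert-butyl(dimethyl)silyl]oxy}oct-1-en-1-yl]-3-hydroxy-2-methyloctahydroquinoline-1(2H)-carboxylate | O[C@H]1C[C@H]2[C@@H](/C=C\CC[C@H](O[Si](C)(C)C(C)(C)C)CCC)CCC[C@H]2N(C(=O)OC(C)(C)C)[C@@H]1C | intermediate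
31 | tert-butyl (2R,3S,4aS,5S,8aR)-5-[(5R)-5-{[tert-butyl(dimethyl)silyl]oxy}octyl]-3-hydroxy-2-methyloctahydroquinoline-1(2H)-carboxylate | O[C@H]1C[C@H]2[C@@H](CCCC[C@H](O[Si](C)(C)C(C)(C)C)CCC)CCC[C@H]2N(C(=O)OC(C)(C)C)[C@@H]1C | intermediate
32 | (2E)-oct-2-enoic acid | CCCCC/C=C/C(=O)O | starting material
33 | tert-butyl (2R,3R,4aS,5S,8aR)-5-[(5R)-5-{[tert-butyl(dimethyl)silyl]oxy}octyl]-2-methyl-3-[(2E)-oct-2-enoyloxy]octahydroquinoline-1(2H)-carboxylate | CCCCC/C=C/C(=O)O[C@@H]1C[C@H]2[C@@H](CCCC[C@H](O[Si](C)(C)C(C)(C)C)CCC)CCC[C@H]2N(C(=O)OC(C)(C)C)[C@@H]1C | intermediate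
34 | (2R,3R,4aS,5S,8aR)-5-[(5R)-5-hydroxyoctyl]-2-methyldecahydroquinolin-3-yl (2E)-oct-2-enoate | CCCCC/C=C/C(=O)O[C@@H]1C[C@H]2[C@@H](CCCC[C@H](O)CCC)CCC[C@H]2N[C@@H]1C | target

**Step count and risks**

Total step count: 21. Longest linear sequence: 16 steps (steps 1–12, then 18–21); the side-chain branch is steps 13–17.

Steps most likely to fail:

1. Step 10. The ester tether may be too reluctant to take up the cisoid conformation that the lactone-forming transition state needs, and the tether forces the electronically disfavoured regiochemistry, so cycloaddition may lose to acrylate polymerisation or to a 1,5-hydrogen shift in the diene. The fallback uses a doubly activated dienophile with a traceless carboxyl group; it sets out from 15 and comes back at 19. Alcohol 15 is acylated with maleic anhydride (Et3N, DMAP cat., CH2Cl2) to the hydrogen maleate F1. F1 is heated in toluene, where the free carboxyl on C6 makes C4a–C5 bonding electronically matched, to give the cycloadduct acid F2 (6-carboxy analogue of 18, carboxyl cis to C1′). The enecarbamate is hydrogenated first (H2, Pd/C) to the saturated acid F3, so that the later C6 radical has no homoallylic enecarbamate to rearrange onto. F3 is converted (N-hydroxypyridine-2-thione, DCC, DMAP cat.) into the Barton ester F4, and Barton reductive decarboxylation (tBuSH, visible light) replaces the carboxyl by hydrogen to give 19.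

2. Step 20. Elimination towards C3–C4, or incomplete inversion, may compete on a hindered secondary alcohol that must be attacked on the face carrying the C2 methyl, and the acid is a weaker Mitsunobu partner than the usual nitrobenzoic acids. The fallback sets out from 31 and comes back at 33. Alcohol 31 is oxidised (Dess–Martin periodinane, CH2Cl2) to the ketone F5. Reduction with LiBH(sBu)3 in THF at −78 °C should deliver hydride anti to the C2 methyl and give the cis (3R) alcohol F6. F6 is then esterified with 32 with retention (EDC·HCl, DMAP, CH2Cl2) to give 33.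

3. Step 11. The hindered trisubstituted enecarbamate may hydrogenate sluggishly on the catalyst surface, or facial selectivity may erode if adsorption is forced. The fallback replaces surface hydrogenation by ionic hydrogenation; it sets out from 18 and comes back at 19. Brief treatment with TFA (2 equiv) and Et3SiH in CH2Cl2 at −40 °C should protonate C8 to the N-acyliminium trifluoroacetate F7, and stereoelectronically controlled axial hydride delivery anti to the lactone bridge should then give 19 with the carbamate intact.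

Further compounds
F1 | step 10 | (2Z)-4-{[(2R,3S)-1-(tert-butoxycarbonyl)-6-ethenyl-2-methyl-1,2,3,4-tetrahydropyridin-3-yl]oxy}-4-oxobut-2-enoic acid (hydrogen maleate of 15) | C[C@H]1N(C(=O)OC(C)(C)C)C(C=C)=CC[C@@H]1OC(=O)/C=C\C(=O)O
F2 | step 10 | 6-carboxy analogue of 18 (carboxyl on C6 cis to C1′) | O=C1O[C@H]2C[C@H]3[C@@H]1[C@@H](C(=O)O)CC=C3N(C(=O)OC(C)(C)C)[C@@H]2C
F3 | step 10 | 6-carboxy analogue of 19 | O=C1O[C@H]2C[C@H]3[C@@H]1[C@@H](C(=O)O)CC[C@H]3N(C(=O)OC(C)(C)C)[C@@H]2C
F4 | step 10 | 2-thioxopyridin-1(2H)-yl ester of F3 (Barton ester) | O=C1O[C@H]2C[C@H]3[C@@H]1[C@@H](C(=O)ON4C=CC=CC4=S)CC[C@H]3N(C(=O)OC(C)(C)C)[C@@H]2C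
F5 | step 20 | tert-butyl (2R,4aS,5S,8aR)-5-[(5R)-5-{[tert-butyl(dimethyl)silyl]oxy}octyl]-2-methyl-3-oxooctahydroquinoline-1(2H)-carboxylate | O=C1C[C@H]2[C@@H](CCCC[C@H](O[Si](C)(C)C(C)(C)C)CCC)CCC[C@H]2N(C(=O)OC(C)(C)C)[C@@H]1C
F6 | step 20 | tert-butyl (2R,3R,4aS,5S,8aR)-5-[(5R)-5-{[tert-butyl(dimethyl)silyl]oxy}octyl]-3-hydroxy-2-methyloctahydroquinoline-1(2H)-carboxylate | O[C@@H]1C[C@H]2[C@@H](CCCC[C@H](O[Si](C)(C)C(C)(C)C)CCC)CCC[C@H]2N(C(=O)OC(C)(C)C)[C@@H]1C
F7 | step 11 | N-acyliminium trifluoroacetate formed from 18 by protonation at C8 | O=C1O[C@H]2C[C@H]3[C@@H]1CCCC3=[N+](C(=O)OC(C)(C)C)[C@@H]2C.[O-]C(=O)C(F)(F)F
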